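## Retrosynthetic overview

1. Target 21 ⇐ 20 ⇐ 17 ⇐ 11. The acetate arm at C3 and the long side chain at C6 are put on last, each by axial addition of a silyl nucleophile to a cyclic peroxycarbenium ion of the bis-methoxy-1,2-dioxane 11, whose only stereocentre is C4.
2. 11 ⇐ 8. Ozonolysis in methanol of a γ,δ-unsaturated ethyl ketone turns C3 into a methoxy hydroperoxide that closes on the C6 ketone; this makes the O–O bridge and the 1,2-dioxane ring.
3. 8 ⇐ 6 ⇐ 4. The C4–C5 bond (ethyl-bearing CH to ring CH2) is made by a Claisen ring expansion of the cyclic ketene acetal from carbonate 4. It closes a temporary seven-membered lactone and transfers the carbonate C–O stereocentre to C4; the two extra lactone atoms later leave as glycolaldehyde.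
4. Enabling feature: C3 and C6 are the two ring carbons bound to the peroxide oxygens, so C3–C4–C5–C6 is a masked 1,4-dicarbonyl unit (a γ,δ-unsaturated carbonyl, the Claisen retron) with C4–C5 as the sigmatropic bond. In the chair with both ethyl groups equatorial, the acetate arm (C3) and the side chain (C6) of the target are exactly the two axial groups.
5. Ring order: dioxolanone (step 1) → oxepinone (step 3, temporary) → 1,2-dioxane (step 6). Side-chain piece 16 comes from a second chirality-transferring Claisen rearrangement (steps 7–9).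

Key step: step 3

Remark: the ring locants of the target (O1, O2, C3 = CH bearing the acetate arm, C4 = CH bearing ethyl, C5 = CH2, C6 = quaternary carbon) are used for every 1,2-dioxane below. Compounds 1, 3, 12 and all reagents are taken as commercially available.

## Route

Step 1
Reactants: 1 (2S)-but-3-ene-1,2-diol
Product: 2 (4S)-4-ethenyl-1,3-dioxolan-2-one
Conditions: CDI (1.2 equiv), CH2Cl2, 0 → 20 °C
Reagents that add atoms: 1,1'-carbonyldiimidazole, O=C(n1ccnc1)n1ccnc1
Why: Double acyl substitution of the 1,2-diol on CDI closes the five-membered cyclic carbonate (carbonate formation) and leaves the stereocentre untouched.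

Step 2
Reactants: 2 (4S)-4-ethenyl-1,3-dioxolan-2-one; 3 (3E)-hex-3-ene
Product: 4 (4S)-4-[(1E)-but-1-en-1-yl]-1,3-dioxolan-2-one
Conditions: RuCl2(H2IMes)(=CH-C6H4-2-O-i-Pr) (second-generation Hoveyda–Grubbs catalyst, 3 mol %), 3 (5 equiv), CH2Cl2, 40 °C
Reagents that add atoms: none
Why: Olefin cross-metathesis of the terminal, allylically oxygenated alkene with an excess of the symmetrical internal alkene should give the E-disubstituted alkene (the α-branch favours E), with the stereocentre as a spectator.

Step 3
Reactants: 4 (4S)-4-[(1E)-but-1-en-1-yl]-1,3-dioxolan-2-one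
Product: 6 (4S)-4-ethyl-4,7-dihydrooxepin-2(3H)-one, via cyclic ketene acetal 5 (not isolated)
Conditions: Cp2TiMe2 (3 equiv), pyridine (trace), toluene, 70 °C, dark; then 110 °C
Reagents that add atoms: dimethyltitanocene Cp2TiMe2, [CH3-].[CH3-].[Ti+4].[cH-]1cccc1.[cH-]1cccc1
Why: On heating, Cp2TiMe2 loses methane to give Cp2Ti=CH2, which methylenates the carbonate carbonyl through an oxatitanacyclobutane and unmasks the 2-methylidene-1,3-dioxolane 5; this allyl vinyl ether then undergoes a [3,3]-sigmatropic (Claisen) shift in which the new exocyclic CH2 bonds to the ethyl-bearing alkene terminus while the allylic C–O bond breaks. The closest known reaction type is the methylenation/Claisen ring expansion of alkenyl-substituted cyclic carbonates (or of selenoxide-derived cyclic ketene acetals) to medium-ring lactones. The seven-membered lactone is closed by the new C–C bond in a pericyclic ring expansion of the five-membered ring; the small ring holds the CH2O arm of the carbinol carbon pseudo-axial in the bicyclic transition state, so the ring alkene is Z. The new stereocentre (the ethyl-bearing carbon, S, later C4 of the target) is set by suprafacial 1,3-chirality transfer from the C–O stereocentre of 4, which is consumed: with the S carbinol carbon and the E alkene the methylene can reach only the face that gives S. The step needs geometrically pure E alkene (Z material would give the enantiomeric centre) and exclusion of acid (ketene acetal hydrolysis); the E-selective metathesis of step 2 and base-washed glassware with a trace of pyridine are to secure both.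

Step 4
Reactants: 6 (4S)-4-ethyl-4,7-dihydrooxepin-2(3H)-one
Product: 7 (3S,4Z)-3-ethyl-6-hydroxy-N-methoxy-N-methylhex-4-enamide
Conditions: MeNH(OMe)·HCl, i-PrMgCl (3 equiv), THF, −20 → 0 °C
Reagents that add atoms: N,O-dimethylhydroxylamine hydrochloride, CNOC.Cl
Why: Aminolysis of the lactone by the chloromagnesium amide (Weinreb amide formation) opens the temporary ring, and the stereocentre, being β to the carbonyl, cannot epimerise.

Step 5
Reactants: 7 (3S,4Z)-3-ethyl-6-hydroxy-N-methoxy-N-methylhex-4-enamide
Product: 8 (5S,6Z)-5-ethyl-8-hydroxyoct-6-en-3-one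
Conditions: EtMgBr (2.5 equiv), THF, 0 °C; aq. NH4Cl
Reagents that add atoms: ethylmagnesium bromide, CC[Mg]Br
Why: Grignard addition to the Weinreb amide stops at the ketone because of the chelated tetrahedral intermediate, the free hydroxyl only consuming one further equivalent; this ethyl group becomes the C6 ethyl of the target.

Step 6
Reactants: 8 (5S,6Z)-5-ethyl-8-hydroxyoct-6-en-3-one
Product: 11 (4S)-4,6-diethyl-3,6-dimethoxy-1,2-dioxane, via methoxy hydroperoxide 9 (not isolated), via dioxanol 10 (not isolated)
Conditions: O3, CH2Cl2–MeOH 4:1, −78 °C, then N2 purge; p-TsOH (cat.), MeOH, 0 → 20 °C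
Reagents that add atoms: ozone, [O-][O+]=O; methanol, CO
Why: Ozonolysis in methanol should place the carbonyl oxide on the alkene carbon remote from the electron-withdrawing CH2OH group (C3), methanol traps it as the α-methoxy hydroperoxide 9, the OOH group adds to the ketone (6-exo-trig) to give the cyclic peroxy hemiketal 10, and acid-catalysed exchange gives the bis-methyl ketal 11; C3 and C6 form as epimer mixtures that converge later and C4 is untouched.

Step 7
Reactants: 12 (2E)-pent-2-enal
Product: 13 (3R,4E)-hept-4-en-3-ol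
Conditions: Et2Zn (1.5 equiv), (2R)-(+)-3-exo-morpholinoisoborneol [(+)-MIB] (4 mol %), hexane, 0 °C; aq. NH4Cl
Reagents that add atoms: diethylzinc, CC[Zn]CC
Why: Amino-alcohol-catalysed enantioselective 1,2-addition of diethylzinc to the enal, where (+)-MIB, the antipode of the ligand that gives (S)-1-phenylpropanol from benzaldehyde, should deliver the R carbinol.

Step 8
Reactants: 13 (3R,4E)-hept-4-en-3-ol
Product: 15 (4R,5E)-4-ethyloct-5-en-2-one, via allyl isopropenyl ether 14 (not isolated)
Conditions: 2-methoxypropene (6 equiv), propionic acid (cat.), xylene, sealed vessel, 130 °C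
Reagents that add atoms: 2-methoxypropene, COC(C)=C
Why: Saucy–Marbet (ketal) Claisen rearrangement: acid-catalysed exchange gives the allyl isopropenyl ether, which rearranges through a chair transition state with the carbinol ethyl group equatorial, so the E alkene forms and the R carbinol configuration is transferred suprafacially to the new R stereocentre (C10 of the target).

Step 9
Reactants: 15 (4R,5E)-4-ethyloct-5-en-2-one
Product: 16 trimethyl{[(4R,5E)-4-ethylocta-1,5-dien-2-yl]oxy}silane
Conditions: LiN(i-Pr)2 (LDA), THF, −78 °C; then Me3SiCl, Et3N, −78 → 0 °C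
Reagents that add atoms: chlorotrimethylsilane, C[Si](C)(C)Cl
Why: Kinetic deprotonation of the methyl ketone at the less hindered methyl group and O-silylation give the terminal silyl enol ether (regioselective enolisation), the β-stereocentre being unaffected.

Step 10
Reactants: 11 (4S)-4,6-diethyl-3,6-dimethoxy-1,2-dioxane; 16 trimethyl{[(4R,5E)-4-ethylocta-1,5-dien-2-yl]oxy}silane
Product: 17 (4R,5E)-1-[(4S,6R)-4,6-diethyl-3-methoxy-1,2-dioxan-6-yl]-4-ethyloct-5-en-2-one
Conditions: 16 (1.5 equiv), TMSOTf (0.2 equiv), CH2Cl2, −78 °C; then pyridine, aq. NaHCO3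
Reagents that add atoms: none
Why: TMSOTf ionises the ketal carbon C6 (tertiary peroxycarbenium ion) in preference to the acetal carbon C3, and the enol silane adds (Mukaiyama-type substitution) along the axial trajectory of the half-chair that keeps the C4 ethyl group pseudo-equatorial, which places the side chain axial and trans to the C4 ethyl group as in the target (the label 6R arises only because the oxo group changes the CIP ranking).

Step 11
Reactants: 17 (4R,5E)-1-[(4S,6R)-4,6-diethyl-3-methoxy-1,2-dioxan-6-yl]-4-ethyloct-5-en-2-one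
Product: 18 (4R,5E)-1-[(4S,6R)-4,6-diethyl-3-methoxy-1,2-dioxan-6-yl]-4-ethyloct-5-en-2-ol
Conditions: NaBH4, CeCl3·7H2O, MeOH, −40 °C
Reagents that add atoms: none
Why: Luche reduction gives the alcohol (epimer mixture, of no consequence) under near-neutral conditions that avoid base-induced β-elimination of the peroxide, and dialkyl peroxides are inert to NaBH4.

Step 12
Reactants: 18 (4R,5E)-1-[(4S,6R)-4,6-diethyl-3-methoxy-1,2-dioxan-6-yl]-4-ethyloct-5-en-2-ol
Product: 19 O-{(4R,5E)-1-[(4S,6R)-4,6-diethyl-3-methoxy-1,2-dioxan-6-yl]-4-ethyloct-5-en-2-yl} 1H-imidazole-1-carbothioate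
Conditions: 1,1'-thiocarbonyldiimidazole, DMAP (cat.), CH2Cl2, 35 °C
Reagents that add atoms: 1,1'-thiocarbonyldiimidazole, S=C(n1ccnc1)n1ccnc1
Why: Thioacylation of the secondary alcohol gives the imidazolyl thiocarbamate needed for radical deoxygenation.

Step 13
Reactants: 19 O-{(4R,5E)-1-[(4S,6R)-4,6-diethyl-3-methoxy-1,2-dioxan-6-yl]-4-ethyloct-5-en-2-yl} 1H-imidazole-1-carbothioate
Product: 20 (4S,6S)-4,6-diethyl-6-[(4R,5E)-4-ethyloct-5-en-1-yl]-3-methoxy-1,2-dioxane
Conditions: Bu3SnH, Et3B (cat.), trace air, toluene, 20 °C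
Reagents that add atoms: none
Why: Barton–McCombie deoxygenation: the stannyl radical adds to C=S, fragmentation gives a secondary alkyl radical that is γ to the peroxide (too remote for fast attack on O–O) and takes H from Bu3SnH, while room-temperature initiation spares the O–O bond and the alkene.

Step 14
Reactants: 20 (4S,6S)-4,6-diethyl-6-[(4R,5E)-4-ethyloct-5-en-1-yl]-3-methoxy-1,2-dioxane
Product: 21 methyl 2-{(3S,4S,6S)-4,6-diethyl-6-[(4R,5E)-4-ethyloct-5-en-1-yl]-1,2-dioxan-3-yl}acetate
Conditions: 1-(tert-butyldimethylsilyloxy)-1-methoxyethene (3 equiv), TMSOTf (0.3 equiv), CH2Cl2, −78 °C; then pyridine, aq. NaHCO3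
Reagents that add atoms: 1-(tert-butyldimethylsilyloxy)-1-methoxyethene, C=C(OC)O[Si](C)(C)C(C)(C)C
Why: TMSOTf ionises the peroxyacetal at C3 to the cyclic peroxycarbenium ion and the silyl ketene acetal adds (Mukaiyama-type substitution) axially on the half-chair in which both ethyl groups stay equatorial, on the face opposite to the axial side chain at C6, so the acetate arm ends axial and cis to the C4 ethyl group (3S).

## Compound list

1 | (2S)-but-3-ene-1,2-diol | C=C[C@@H](CO)O | starting material
2 | (4S)-4-ethenyl-1,3-dioxolan-2-one | C=C[C@H]1COC(=O)O1 | intermediate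
3 | (3E)-hex-3-ene | CC/C=C/CC | starting material
4 | (4S)-4-[(1E)-but-1-en-1-yl]-1,3-dioxolan-2-one | CC/C=C/[C@H]1COC(=O)O1 | intermediate
5 | (4S)-4-[(1E)-but-1-en-1-yl]-2-methylidene-1,3-dioxolane | CC/C=C/[C@H]1COC(=C)O1 | intermediate (not isolated)
6 | (4S)-4-ethyl-4,7-dihydrooxepin-2(3H)-one (ring alkene Z) | CC[C@H]1CC(=O)OCC=C1 | intermediate
7 | (3S,4Z)-3-ethyl-6-hydroxy-N-methoxy-N-methylhex-4-enamide | CC[C@@H](CC(=O)N(C)OC)/C=C\CO | intermediate
8 | (5S,6Z)-5-ethyl-8-hydroxyoct-6-en-3-one | CC[C@@H](CC(=O)CC)/C=C\CO | intermediate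
9 | (5S)-5-ethyl-6-hydroperoxy-6-methoxyhexan-3-one (C6 epimers) | CC[C@@H](CC(=O)CC)C(OC)OO | intermediate (not isolated)
10 | (4S)-4,6-diethyl-3-methoxy-1,2-dioxan-6-ol (C3 and C6 epimers) | CCC1(O)C[C@H](CC)C(OC)OO1 | intermediate (not isolated)
11 | (4S)-4,6-diethyl-3,6-dimethoxy-1,2-dioxane (C3 and C6 epimers) | CCC1(OC)C[C@H](CC)C(OC)OO1 | intermediate
12 | (2E)-pent-2-enal | CC/C=C/C=O | starting material
13 | (3R,4E)-hept-4-en-3-ol | CC/C=C/[C@H](O)CC | intermediate
14 | (3R,4E)-3-(prop-1-en-2-yloxy)hept-4-ene | CC/C=C/[C@H](OC(C)=C)CC | intermediate (not isolated)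
15 | (4R,5E)-4-ethyloct-5-en-2-one | CC/C=C/[C@H](CC)CC(C)=O | intermediate
16 | trimethyl{[(4R,5E)-4-ethylocta-1,5-dien-2-yl]oxy}silane | CC/C=C/[C@H](CC)CC(=C)O[Si](C)(C)C | intermediate
17 | (4R,5E)-1-[(4S,6R)-4,6-diethyl-3-methoxy-1,2-dioxan-6-yl]-4-ethyloct-5-en-2-one (C3 epimers) | CC/C=C/[C@H](CC)CC(=O)C[C@@]1(CC)C[C@H](CC)C(OC)OO1 | intermediate
18 | (4R,5E)-1-[(4S,6R)-4,6-diethyl-3-methoxy-1,2-dioxan-6-yl]-4-ethyloct-5-en-2-ol (carbinol and C3 epimers) | CC/C=C/[C@H](CC)CC(O)C[C@@]1(CC)C[C@H](CC)C(OC)OO1 | intermediate
19 | O-{(4R,5E)-1-[(4S,6R)-4,6-diethyl-3-methoxy-1,2-dioxan-6-yl]-4-ethyloct-5-en-2-yl} 1H-imidazole-1-carbothioate | CC/C=C/[C@H](CC)CC(OC(=S)n2ccnc2)C[C@@]1(CC)C[C@H](CC)C(OC)OO1 | intermediate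
20 | (4S,6S)-4,6-diethyl-6-[(4R,5E)-4-ethyloct-5-en-1-yl]-3-methoxy-1,2-dioxane (C3 epimers) | CC/C=C/[C@H](CC)CCC[C@@]1(CC)C[C@H](CC)C(OC)OO1 | intermediate
21 | methyl 2-{(3S,4S,6S)-4,6-diethyl-6-[(4R,5E)-4-ethyloct-5-en-1-yl]-1,2-dioxan-3-yl}acetate | CC/C=C/[C@H](CC)CCC[C@@]1(CC)C[C@H](CC)[C@H](CC(=O)OC)OO1 | target

## Step count and risks

Total step count: 14. Longest linear sequence: 11 steps (steps 1–6 and 10–14); the side-chain branch (steps 7–9) joins at step 10.

Steps most likely to fail:

**Step 3 (key step).** The carbonate carbonyl is only weakly electrophilic, so methylenation may stall, and the acid-labile ketene acetal 5 may hydrolyse or oligomerise on the titanium residues before it rearranges. Any Z-alkenyl material carried in from step 2 would rearrange to the enantiomeric centre and erode the configurational purity at C4. The fallback makes the ketene acetal by selenoxide elimination instead of carbonyl methylenation; it sets out from 4 and returns at 6. Methanolysis of 4 (K2CO3, MeOH) gives (2S,3E)-hex-3-ene-1,2-diol F1, which can be freed from Z isomer at this stage. Acetal exchange with (2,2-diethoxyethyl)(phenyl)selane (PPTS, toluene, 80 °C) gives (4S)-4-[(1E)-but-1-en-1-yl]-2-[(phenylselanyl)methyl]-1,3-dioxolane F2. NaIO4/NaHCO3 in aqueous MeOH gives the selenoxide F3, and thermolysis with DBU in xylene at 140 °C effects syn-elimination to 5, which rearranges in the same flask to 6.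

**Step 6.** The primary ozonide may fragment in the opposite sense (carbonyl oxide on the two-carbon piece), or the hydroperoxy acetal may be solvolysed before it closes on the ketone; both drain material into peroxide-free keto aldehyde acetals. The fallback separates C=C cleavage from O–O introduction; it sets out from 8 and returns at 11. Dihydroxylation (OsO4 cat., N-methylmorpholine N-oxide, acetone–H2O) gives (5S)-5-ethyl-6,7,8-trihydroxyoctan-3-one F4. NaIO4 cleavage gives (2S)-2-ethyl-4-oxohexanal F5, to be used at once because its α-stereocentre can epimerise. Acid-catalysed peroxyketalisation of this 1,4-dicarbonyl compound with 50 % aqueous H2O2 in MeOH (cat. p-TsOH, 0 °C) closes the 1,2-dioxane, and methanol exchange gives 11.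

**Step 14.** Addition to the secondary peroxycarbenium ion may show poor facial selectivity (C3 epimer), or the Lewis acid may trigger heterolysis of the O–O bond. The fallback replaces peroxycarbenium chemistry by Wittig olefination and intramolecular hydroperoxide conjugate addition; it sets out from 20 and returns at 21. Hydrolysis of the peroxyacetal (PPTS, THF–H2O) gives (4S,6S)-4,6-diethyl-6-[(4R,5E)-4-ethyloct-5-en-1-yl]-1,2-dioxan-3-ol F6. Methyl (triphenylphosphoranylidene)acetate in CH2Cl2 olefinates its open hydroperoxy aldehyde form to methyl (2E,4S,6S,10R,11E)-4,6,10-triethyl-6-hydroperoxytetradeca-2,11-dienoate F7. Et2NH in CF3CH2OH induces 6-exo conjugate addition of the hydroperoxide to give 21 together with its C3 epimer, which are to be separated. This closure is expected to be less selective for the 3,4-cis isomer than step 14; the unwanted epimer can be resubmitted to the base because the addition is reversible.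

## Further compounds

F1 | step 3 | (2S,3E)-hex-3-ene-1,2-diol | CC/C=C/[C@H](O)CO
F2 | step 3 | (4S)-4-[(1E)-but-1-en-1-yl]-2-[(phenylselanyl)methyl]-1,3-dioxolane | CC/C=C/[C@H]1COC(C[Se]c2ccccc2)O1
F3 | step 3 | (4S)-4-[(1E)-but-1-en-1-yl]-2-[(phenylseleninyl)methyl]-1,3-dioxolane | CC/C=C/[C@H]1COC(C[Se](=O)c2ccccc2)O1
F4 | step 6 | (5S)-5-ethyl-6,7,8-trihydroxyoctan-3-one | CC[C@@H](CC(=O)CC)C(O)C(O)CO
F5 | step 6 | (2S)-2-ethyl-4-oxohexanal | CC[C@@H](CC(=O)CC)C=O
F6 | step 14 | (4S,6S)-4,6-diethyl-6-[(4R,5E)-4-ethyloct-5-en-1-yl]-1,2-dioxan-3-ol | CC/C=C/[C@H](CC)CCC[C@@]1(CC)C[C@H](CC)C(O)OO1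
F7 | step 14 | methyl (2E,4S,6S,10R,11E)-4,6,10-triethyl-6-hydroperoxytetradeca-2,11-dienoate | CC/C=C/[C@H](CC)CCC[C@](CC)(OO)C[C@H](CC)/C=C/C(=O)OC
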